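The 3(2H)-furanone ring (O–C3=C2–C1(=O)–C10, germacrane numbering) is opened at the O–C3 bond and at the bond from the quaternary C10 to its methyl group (C14). One π-acid-catalysed step on an acyclic precursor closes this ring and shifts the methyl group from C1 to C10. It gives the C2=C3 enol ether, the C1 ketone and the C10 stereocentre at once by transfer of chirality. The precursor is an (R)-2-hydroxy-2-methyl alkynyl ketone: C10 ketone bearing the PMB-protected C8–C9 chain, free tertiary C1 carbinol, C2≡C3 alkyne conjugated to the Z C4=C5 alkene, and C6 as a TBDPS ether.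

Key step: step 6

Assumption: the SMILES is read as (6R,7R,8R,10R,11S), 4Z, with an 8-O-angelate; in step 2 the ligand enantiomer is chosen so that 4 is formed, as checked in the first run; in step 9 the ligand enantiomer named is the one expected to give the (R)-carbinol and is exchanged for its antipode if the first run shows the opposite sense.

Step 1
Reactants: 1 (Z)-3-methylpent-2-en-4-yn-1-ol
Product: 2 (Z)-tert-butyl[(3-methylpent-2-en-4-yn-1-yl)oxy]diphenylsilane
Conditions: TBDPSCl, imidazole, CH2Cl2, 0 °C → rt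
Reagents that add atoms: tert-butyl(chloro)diphenylsilane, CC(C)(C)[Si](Cl)(c1ccccc1)c1ccccc1
Why: Standard silylation of a primary allylic alcohol; the bulky, weakly nucleophilic TBDPS ether is chosen so that O6 of the Z-enyne cannot compete for C3 in step 6 and can later be removed with fluoride beside the PMB ether.

Step 2
Reactants: 2 (Z)-tert-butyl[(3-methylpent-2-en-4-yn-1-yl)oxy]diphenylsilane; 3 methyl pyruvate
Product: 4 methyl (2R,5Z)-7-[(tert-butyldiphenylsilyl)oxy]-2-hydroxy-2,5-dimethylhept-5-en-3-ynoate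
Conditions: Zn(OTf)2 (20 mol%), threo-2-(dimethylamino)-1-(4-nitrophenyl)-3-(tert-butyldimethylsilyloxy)propan-1-ol (22 mol%, the enantiomer that furnishes the (R)-carbinol), Et3N (30 mol%), toluene, 60 °C
Reagents that add atoms: none
Why: Zinc-mediated catalytic asymmetric addition of a terminal alkyne to an α-keto ester, in which the ligand-bound zinc acetylide adds to one face of the pyruvate ketone and sets the (R)-tertiary carbinol that becomes C1.

Step 3
Reactants: 4 methyl (2R,5Z)-7-[(tert-butyldiphenylsilyl)oxy]-2-hydroxy-2,5-dimethylhept-5-en-3-ynoate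
Product: 5 (2R,5Z)-7-[(tert-butyldiphenylsilyl)oxy]-2-hydroxy-N-methoxy-N,2,5-trimethylhept-5-en-3-ynamide
Conditions: MeNH(OMe)·HCl, i-PrMgCl, THF, −20 → 0 °C
Reagents that add atoms: N,O-dimethylhydroxylamine hydrochloride, CNOC.Cl
Why: Direct Weinreb aminolysis of the ester by the chloromagnesium amide; the tertiary alkoxide forms first and is inert, and no stereocentre is touched.

Step 4
Reactants: 5 (2R,5Z)-7-[(tert-butyldiphenylsilyl)oxy]-2-hydroxy-N-methoxy-N,2,5-trimethylhept-5-en-3-ynamide; 6 vinylmagnesium bromide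
Product: 7 (4R,7Z)-9-[(tert-butyldiphenylsilyl)oxy]-4-hydroxy-4,7-dimethylnona-1,7-dien-5-yn-3-one
Conditions: 6 (3.5 equiv), THF, −20 → 0 °C; inverse quench into cold aq. NaHSO4
Reagents that add atoms: none
Why: Weinreb ketone synthesis, in which the Grignard addition stops at the chelated tetrahedral intermediate, and the acidic inverse quench keeps the released amine from adding to the new vinyl ketone.

Step 5
Reactants: 7 (4R,7Z)-9-[(tert-butyldiphenylsilyl)oxy]-4-hydroxy-4,7-dimethylnona-1,7-dien-5-yn-3-one; 8 4-methoxybenzyl alcohol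
Product: 9 (4R,7Z)-9-[(tert-butyldiphenylsilyl)oxy]-4-hydroxy-1-[(4-methoxybenzyl)oxy]-4,7-dimethylnon-7-en-5-yn-3-one (C8 PMB ether, C10 ketone, (R)-C1 carbinol with methyl, C2≡C3, Z-C4=C5, C6 TBDPS ether)
Conditions: 8 (5 equiv), PMe3 (10 mol%), THF, rt
Reagents that add atoms: none
Why: Phosphine-catalysed oxa-Michael addition of the benzylic alcohol to an α′-hydroxy vinyl ketone, a particularly reactive acceptor, under neutral conditions that leave the α-ketol unrearranged.

Step 6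
Reactants: 9 (4R,7Z)-9-[(tert-butyldiphenylsilyl)oxy]-4-hydroxy-1-[(4-methoxybenzyl)oxy]-4,7-dimethylnon-7-en-5-yn-3-one
Product: 10 (2R)-5-[(2Z)-4-[(tert-butyldiphenylsilyl)oxy]but-2-en-2-yl]-2-{2-[(4-methoxybenzyl)oxy]ethyl}-2-methylfuran-3(2H)-one
Conditions: PtCl2 (5 mol%), toluene, 80 °C
Reagents that add atoms: none
Why: The π-acid coordinates the C2≡C3 alkyne, the C10 ketone oxygen adds to C3, and the resulting cyclic oxocarbenium ion is quenched by a 1,2-shift of the C14 methyl group from the carbinol carbon C1 to C10 (α-ketol/semipinacol type), after which the C1 hydroxyl becomes the C1 ketone and protodemetalation at C2 frees the catalyst. The closest known reaction type is the Pt(II)- or Au(III)-catalysed domino heterocyclisation/1,2-alkyl migration of 2-hydroxy-2-alkynyl ketones to 3(2H)-furanones. The furanone ring closes in the 5-endo-dig mode through the new O–C3 bond. The only new stereocentre, C10, is substrate-controlled: the methyl group migrates suprafacially across the C1–C10 bond, so the (R)-configuration of the carbinol is relayed to (R)-C10. The step needs the ketone oxygen to win C3 against the C6 oxygen and against Meyer–Schuster ionisation, and it needs a single migrating group; the bulky TBDPS ether blocks the 5-exo attack that a Z-enynol oxygen would make, the tertiary hydroxyl is left free to drive the shift, and methyl is the only exocyclic carbon substituent on C1.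

Step 7
Reactants: 10 (2R)-5-[(2Z)-4-[(tert-butyldiphenylsilyl)oxy]but-2-en-2-yl]-2-{2-[(4-methoxybenzyl)oxy]ethyl}-2-methylfuran-3(2H)-one
Product: 11 (2R)-5-[(2Z)-4-hydroxybut-2-en-2-yl]-2-{2-[(4-methoxybenzyl)oxy]ethyl}-2-methylfuran-3(2H)-one
Conditions: TBAF, AcOH, THF, 0 °C → rt
Reagents that add atoms: none
Why: Fluoride-mediated desilylation under acetic acid buffering, to which the PMB ether and the vinylogous ester are inert.

Step 8
Reactants: 11 (2R)-5-[(2Z)-4-hydroxybut-2-en-2-yl]-2-{2-[(4-methoxybenzyl)oxy]ethyl}-2-methylfuran-3(2H)-one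
Product: 12 (2Z)-3-[(5R)-5-{2-[(4-methoxybenzyl)oxy]ethyl}-5-methyl-4-oxo-4,5-dihydrofuran-2-yl]but-2-enal
Conditions: Dess–Martin periodinane, NaHCO3, CH2Cl2, 0 °C
Reagents that add atoms: none
Why: Dess–Martin oxidation under bicarbonate buffering converts the allylic alcohol into the enal without acid or base that could isomerise the Z double bond.

Step 9
Reactants: 12 (2Z)-3-[(5R)-5-{2-[(4-methoxybenzyl)oxy]ethyl}-5-methyl-4-oxo-4,5-dihydrofuran-2-yl]but-2-enal; 13 methyl propiolate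
Product: 14 methyl (4R,5Z)-4-hydroxy-6-[(5R)-5-{2-[(4-methoxybenzyl)oxy]ethyl}-5-methyl-4-oxo-4,5-dihydrofuran-2-yl]hept-5-en-2-ynoate
Conditions: 13 (3 equiv), Me2Zn (3 equiv), (S,S)-ProPhenol (10 mol%), Ph3P=O (20 mol%), toluene, 4 °C
Reagents that add atoms: none
Why: Dinuclear zinc–ProPhenol catalysed asymmetric alkynylation of an α,β-unsaturated aldehyde, in which the catalyst delivers the zinc alkynylide to one aldehyde face and sets (6R) independently of the remote C10, while Me2Zn leaves the furanone ketone alone.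

Step 10
Reactants: 14 methyl (4R,5Z)-4-hydroxy-6-[(5R)-5-{2-[(4-methoxybenzyl)oxy]ethyl}-5-methyl-4-oxo-4,5-dihydrofuran-2-yl]hept-5-en-2-ynoate
Product: 17 (5R)-3-iodo-5-[(1Z)-2-[(5R)-5-{2-[(4-methoxybenzyl)oxy]ethyl}-5-methyl-4-oxo-4,5-dihydrofuran-2-yl]prop-1-en-1-yl]furan-2(5H)-one, via stannyl hydroxy ester 15 (not isolated), via stannylbutenolide 16 (not isolated)
Conditions: Bu3SnH, PdCl2(PPh3)2 (3 mol%), THF, 0 °C → rt; then I2, 0 °C
Reagents that add atoms: tributyltin hydride, CCCC[SnH](CCCC)CCCC (tin is carried only in 15 and 16); iodine, II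
Why: Palladium-catalysed syn-hydrostannation of the ynoate puts tin α to the ester and hydrogen on C7, the resulting cis γ-hydroxy enoate lactonises, and iododestannylation with retention gives the α-iodobutenolide without touching C6.

Step 11
Reactants: 17 (5R)-3-iodo-5-[(1Z)-2-[(5R)-5-{2-[(4-methoxybenzyl)oxy]ethyl}-5-methyl-4-oxo-4,5-dihydrofuran-2-yl]prop-1-en-1-yl]furan-2(5H)-one
Product: 18 (5R)-3-methyl-5-[(1Z)-2-[(5R)-5-{2-[(4-methoxybenzyl)oxy]ethyl}-5-methyl-4-oxo-4,5-dihydrofuran-2-yl]prop-1-en-1-yl]furan-2(5H)-one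
Conditions: MeZnCl, Pd(PPh3)4 (5 mol%), THF, 0 °C → rt
Reagents that add atoms: methylzinc chloride, C[Zn]Cl
Why: Negishi cross-coupling of the α-iodobutenolide installs the C13 methyl group under neutral conditions that do not deprotonate the acidic, doubly activated C6–H.

Step 12
Reactants: 18 (5R)-3-methyl-5-[(1Z)-2-[(5R)-5-{2-[(4-methoxybenzyl)oxy]ethyl}-5-methyl-4-oxo-4,5-dihydrofuran-2-yl]prop-1-en-1-yl]furan-2(5H)-one
Product: 19 (5R)-5-[(1Z)-2-[(5R)-5-(2-hydroxyethyl)-5-methyl-4-oxo-4,5-dihydrofuran-2-yl]prop-1-en-1-yl]-3-methylfuran-2(5H)-one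
Conditions: DDQ, CH2Cl2/pH 7 buffer, 0 °C → rt
Reagents that add atoms: none
Why: Oxidative PMB cleavage by hydride abstraction from the electron-rich benzylic position frees the C8 alcohol without acid or base.

Step 13
Reactants: 19 (5R)-5-[(1Z)-2-[(5R)-5-(2-hydroxyethyl)-5-methyl-4-oxo-4,5-dihydrofuran-2-yl]prop-1-en-1-yl]-3-methylfuran-2(5H)-one
Product: 20 2-[(2R)-2-methyl-5-{(1Z)-1-[(2R)-4-methyl-5-oxo-2,5-dihydrofuran-2-yl]prop-1-en-2-yl}-3-oxo-2,3-dihydrofuran-2-yl]acetaldehyde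
Conditions: Dess–Martin periodinane, NaHCO3, CH2Cl2, 0 °C; used crude
Reagents that add atoms: none
Why: Dess–Martin oxidation gives the C8 aldehyde, and the buffered, base-free conditions with direct use avoid retro-oxa-Michael loss of the furanone oxygen from this β-alkoxy aldehyde.

Step 14
Reactants: 20 2-[(2R)-2-methyl-5-{(1Z)-1-[(2R)-4-methyl-5-oxo-2,5-dihydrofuran-2-yl]prop-1-en-2-yl}-3-oxo-2,3-dihydrofuran-2-yl]acetaldehyde
Product: 21 (4Z,6R,7R,8R,10R,11S)-8-hydroxy-1-oxo-3,10-epoxygermacra-2,4-dien-6,12-olide (the 8-deacyl target)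
Conditions: SmI2 (3 equiv), t-BuOH (2 equiv), THF, −78 → 0 °C, syringe-pump addition of 20 (final 2 mM)
Reagents that add atoms: none
Why: Proposed new method: one-electron reduction of the C8 aldehyde should give a samarium(III) ketyl that adds to C7, the β-carbon of the butenolide, anti to the C5–C6 bond (trans-fused lactone, 7R); Sm(III) bridging the ketyl oxygen and the lactone carbonyl should hold O8 on the C12 side while C9 stays in the ring (8R), and the samarium enolate should be protonated at C11 from the samarium-bound face, which is also the more stable arrangement with methyl trans to C8 (11S); the closest known reaction type is the SmI2 ketyl–olefin cyclisation of aldehydes onto unsaturated esters and lactones, established for five- to eight-membered rings but not for this nine-membered oxacycle/ten-membered carbocycle, hence high dilution and no HMPA so that the dienone is spared.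

Step 15
Reactants: 21 (4Z,6R,7R,8R,10R,11S)-8-hydroxy-1-oxo-3,10-epoxygermacra-2,4-dien-6,12-olide; 22 angelic acid [(Z)-2-methylbut-2-enoic acid]
Product: 24 CNP0278264.1 (the 8-O-angelate of 21), via mixed anhydride 23 (not isolated)
Conditions: 22, 2,4,6-trichlorobenzoyl chloride, Et3N, toluene, rt; then 21, 80 °C
Reagents that add atoms: none
Why: Yamaguchi-type acylation through the mixed 2,4,6-trichlorobenzoic anhydride without DMAP is the standard way to make angelates without Z→E isomerisation to the tiglate, and C8 reacts with retention.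

Compound list
1 | (Z)-3-methylpent-2-en-4-yn-1-ol | C#C/C(C)=C\CO | starting material
2 | (Z)-tert-butyl[(3-methylpent-2-en-4-yn-1-yl)oxy]diphenylsilane | C#C/C(C)=C\CO[Si](c1ccccc1)(c1ccccc1)C(C)(C)C | intermediate
3 | methyl pyruvate | COC(=O)C(C)=O | starting material
4 | methyl (2R,5Z)-7-[(tert-butyldiphenylsilyl)oxy]-2-hydroxy-2,5-dimethylhept-5-en-3-ynoate | COC(=O)[C@](C)(O)C#C/C(C)=C\CO[Si](c1ccccc1)(c1ccccc1)C(C)(C)C | intermediate
5 | (2R,5Z)-7-[(tert-butyldiphenylsilyl)oxy]-2-hydroxy-N-methoxy-N,2,5-trimethylhept-5-en-3-ynamide | CON(C)C(=O)[C@](C)(O)C#C/C(C)=C\CO[Si](c1ccccc1)(c1ccccc1)C(C)(C)C | intermediate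
6 | vinylmagnesium bromide | C=C[Mg]Br | starting material
7 | (4R,7Z)-9-[(tert-butyldiphenylsilyl)oxy]-4-hydroxy-4,7-dimethylnona-1,7-dien-5-yn-3-one | C=CC(=O)[C@](C)(O)C#C/C(C)=C\CO[Si](c1ccccc1)(c1ccccc1)C(C)(C)C | intermediate
8 | 4-methoxybenzyl alcohol | COc1ccc(CO)cc1 | starting material
9 | (4R,7Z)-9-[(tert-butyldiphenylsilyl)oxy]-4-hydroxy-1-[(4-methoxybenzyl)oxy]-4,7-dimethylnon-7-en-5-yn-3-one | COc1ccc(COCCC(=O)[C@](C)(O)C#C/C(C)=C\CO[Si](c2ccccc2)(c2ccccc2)C(C)(C)C)cc1 | intermediate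
10 | (2R)-5-[(2Z)-4-[(tert-butyldiphenylsilyl)oxy]but-2-en-2-yl]-2-{2-[(4-methoxybenzyl)oxy]ethyl}-2-methylfuran-3(2H)-one | COc1ccc(COCC[C@@]2(C)OC(=CC2=O)/C(C)=C\CO[Si](c3ccccc3)(c3ccccc3)C(C)(C)C)cc1 | intermediate
11 | (2R)-5-[(2Z)-4-hydroxybut-2-en-2-yl]-2-{2-[(4-methoxybenzyl)oxy]ethyl}-2-methylfuran-3(2H)-one | COc1ccc(COCC[C@@]2(C)OC(=CC2=O)/C(C)=C\CO)cc1 | intermediate
12 | (2Z)-3-[(5R)-5-{2-[(4-methoxybenzyl)oxy]ethyl}-5-methyl-4-oxo-4,5-dihydrofuran-2-yl]but-2-enal | COc1ccc(COCC[C@@]2(C)OC(=CC2=O)/C(C)=C\C=O)cc1 | intermediate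
13 | methyl propiolate | C#CC(=O)OC | starting material
14 | methyl (4R,5Z)-4-hydroxy-6-[(5R)-5-{2-[(4-methoxybenzyl)oxy]ethyl}-5-methyl-4-oxo-4,5-dihydrofuran-2-yl]hept-5-en-2-ynoate | COc1ccc(COCC[C@@]2(C)OC(=CC2=O)/C(C)=C\[C@@H](O)C#CC(=O)OC)cc1 | intermediate
15 | methyl (2E,4R,5Z)-4-hydroxy-6-[(5R)-5-{2-[(4-methoxybenzyl)oxy]ethyl}-5-methyl-4-oxo-4,5-dihydrofuran-2-yl]-2-(tributylstannyl)hepta-2,5-dienoate | COc1ccc(COCC[C@@]2(C)OC(=CC2=O)/C(C)=C\[C@@H](O)/C=C(/[Sn](CCCC)(CCCC)CCCC)C(=O)OC)cc1 | intermediate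
16 | (5R)-5-[(1Z)-2-[(5R)-5-{2-[(4-methoxybenzyl)oxy]ethyl}-5-methyl-4-oxo-4,5-dihydrofuran-2-yl]prop-1-en-1-yl]-3-(tributylstannyl)furan-2(5H)-one | COc1ccc(COCC[C@@]2(C)OC(=CC2=O)/C(C)=C\[C@H]2OC(=O)C([Sn](CCCC)(CCCC)CCCC)=C2)cc1 | intermediate
17 | (5R)-3-iodo-5-[(1Z)-2-[(5R)-5-{2-[(4-methoxybenzyl)oxy]ethyl}-5-methyl-4-oxo-4,5-dihydrofuran-2-yl]prop-1-en-1-yl]furan-2(5H)-one | COc1ccc(COCC[C@@]2(C)OC(=CC2=O)/C(C)=C\[C@H]2OC(=O)C(I)=C2)cc1 | intermediate
18 | (5R)-3-methyl-5-[(1Z)-2-[(5R)-5-{2-[(4-methoxybenzyl)oxy]ethyl}-5-methyl-4-oxo-4,5-dihydrofuran-2-yl]prop-1-en-1-yl]furan-2(5H)-one | COc1ccc(COCC[C@@]2(C)OC(=CC2=O)/C(C)=C\[C@H]2OC(=O)C(C)=C2)cc1 | intermediate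
19 | (5R)-5-[(1Z)-2-[(5R)-5-(2-hydroxyethyl)-5-methyl-4-oxo-4,5-dihydrofuran-2-yl]prop-1-en-1-yl]-3-methylfuran-2(5H)-one | OCC[C@@]1(C)OC(=CC1=O)/C(C)=C\[C@H]1OC(=O)C(C)=C1 | intermediate
20 | 2-[(2R)-2-methyl-5-{(1Z)-1-[(2R)-4-methyl-5-oxo-2,5-dihydrofuran-2-yl]prop-1-en-2-yl}-3-oxo-2,3-dihydrofuran-2-yl]acetaldehyde | O=CC[C@@]1(C)OC(=CC1=O)/C(C)=C\[C@H]1OC(=O)C(C)=C1 | intermediate
21 | (4Z,6R,7R,8R,10R,11S)-8-hydroxy-1-oxo-3,10-epoxygermacra-2,4-dien-6,12-olide | O[C@@H]1C[C@@]2(C)OC(=CC2=O)/C(C)=C\[C@H]2OC(=O)[C@@H](C)[C@@H]21 | intermediate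
22 | angelic acid [(Z)-2-methylbut-2-enoic acid] | C/C=C(/C)C(=O)O | starting material
23 | (Z)-2-methylbut-2-enoic 2,4,6-trichlorobenzoic anhydride | C/C=C(/C)C(=O)OC(=O)c1c(Cl)cc(Cl)cc1Cl | intermediate
24 | CNP0278264.1, (4Z,6R,7R,8R,10R,11S)-8-[(Z)-2-methylbut-2-enoyloxy]-1-oxo-3,10-epoxygermacra-2,4-dien-6,12-olide | C/C=C(/C)C(=O)O[C@@H]1C[C@@]2(C)OC(=CC2=O)/C(C)=C\[C@H]2OC(=O)[C@@H](C)[C@@H]21 | target

Total step count: 15. Longest linear sequence: 15 steps (1 → 24); all other inputs are commercial.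

Steps most likely to fail

1. Step 14 (proposed new method). The medium-ring closure is slow, so the ketyl may instead dimerise to a pinacol, be reduced on to the primary alcohol or add 5-exo to C2 of the furanone. The β-alkoxy aldehyde may also lose the furanone oxygen by retro-oxa-Michael cleavage, or the C8 face may be attacked without chelation control. The fallback uses known chemistry, sets out from iodobutenolide 17 and returns at alcohol 21. Stille coupling of 17 with (tributylstannyl)methanol (Pd(PPh3)4, dioxane, 80 °C) gives the hydroxymethylbutenolide F1, and CBr4/PPh3 gives the allylic bromide F2. DDQ then Dess–Martin oxidation give the bromo alcohol F3 and the bromo aldehyde F4. CrCl2 in THF at high dilution closes the ring by an intramolecular Nozaki–Hiyama–Kishi-type allylation to the α-methylene lactone F5; a closed chair transition state is expected to place the C8 hydroxyl anti (8S). NaBH4 in MeOH at −20 °C reduces the exocyclic methylene in the conjugate sense to the 11S-methyl lactone F6. Dess–Martin oxidation gives the C8 ketone F7, and Luche reduction at −78 °C, with hydride arriving from the peripheral face away from the lactone, returns the 8R alcohol 21.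

2. Step 6 (key step). The tertiary propargylic alcohol may ionise (Meyer–Schuster pathway), the C6 oxygen may still attack C3, PMB alcohol may be lost by β-elimination, or a stepwise shift may erode the transfer of chirality. The fallback reaches the same furanone without the 1,2-shift, sets out from silyl enyne 2 and returns at 10. Commercial (R)-citramalic acid, C[C@@](O)(CC(=O)O)C(=O)O, with 2,2-dimethoxypropane and cat. TsOH gives the dioxolanone acid F8, and BH3·SMe2 reduces the free acid to the alcohol F9. PMB trichloroacetimidate with cat. CSA gives the PMB ether F10. The lithium acetylide of 2 (n-BuLi, THF, −78 °C) opens the dioxolanone with loss of acetone to the γ-hydroxy ynone F11, in which the tertiary carbinol is already C10. Et2NH in EtOH followed by AcOH closes F11 by 5-endo oxa-Michael addition to 10.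

3. Step 2. The catalyst may discriminate poorly between the methyl and ester flanks of pyruvate, and a low ee would be carried into C10 and surface later as diastereomers. The fallback replaces asymmetric catalysis by resolution, sets out from 2 and 3 and returns at Weinreb amide 5. The lithium acetylide of 2 (n-BuLi, THF, −78 °C) adds to 3 to give the racemic ester F12, and LiOH gives the racemic acid F13. Crystallisation of its salt with the appropriate 1-phenylethylamine enantiomer and acidification give the (R)-acid F14, whose configuration is checked by Mosher analysis of a derived sample. EDC/HOBt coupling with N,O-dimethylhydroxylamine then gives 5.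

Further compounds
F1 | step 14 | (5R)-3-(hydroxymethyl)-5-[(1Z)-2-[(5R)-5-{2-[(4-methoxybenzyl)oxy]ethyl}-5-methyl-4-oxo-4,5-dihydrofuran-2-yl]prop-1-en-1-yl]furan-2(5H)-one | COc1ccc(COCC[C@@]2(C)OC(=CC2=O)/C(C)=C\[C@H]2OC(=O)C(CO)=C2)cc1
F2 | step 14 | (5R)-3-(bromomethyl)-5-[(1Z)-2-[(5R)-5-{2-[(4-methoxybenzyl)oxy]ethyl}-5-methyl-4-oxo-4,5-dihydrofuran-2-yl]prop-1-en-1-yl]furan-2(5H)-one | COc1ccc(COCC[C@@]2(C)OC(=CC2=O)/C(C)=C\[C@H]2OC(=O)C(CBr)=C2)cc1
F3 | step 14 | (5R)-3-(bromomethyl)-5-[(1Z)-2-[(5R)-5-(2-hydroxyethyl)-5-methyl-4-oxo-4,5-dihydrofuran-2-yl]prop-1-en-1-yl]furan-2(5H)-one | OCC[C@@]1(C)OC(=CC1=O)/C(C)=C\[C@H]1OC(=O)C(CBr)=C1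
F4 | step 14 | 2-[(2R)-5-{(1Z)-1-[(2R)-4-(bromomethyl)-5-oxo-2,5-dihydrofuran-2-yl]prop-1-en-2-yl}-2-methyl-3-oxo-2,3-dihydrofuran-2-yl]acetaldehyde | O=CC[C@@]1(C)OC(=CC1=O)/C(C)=C\[C@H]1OC(=O)C(CBr)=C1
F5 | step 14 | (4Z,6R,7R,8S,10R)-8-hydroxy-1-oxo-3,10-epoxygermacra-2,4,11(13)-trien-6,12-olide | O[C@H]1C[C@@]2(C)OC(=CC2=O)/C(C)=C\[C@H]2OC(=O)C(=C)[C@@H]21
F6 | step 14 | (4Z,6R,7R,8S,10R,11S)-8-hydroxy-1-oxo-3,10-epoxygermacra-2,4-dien-6,12-olide (8-epimer of 21) | O[C@H]1C[C@@]2(C)OC(=CC2=O)/C(C)=C\[C@H]2OC(=O)[C@@H](C)[C@@H]21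
F7 | step 14 | (4Z,6R,7S,10R,11S)-1,8-dioxo-3,10-epoxygermacra-2,4-dien-6,12-olide | O=C1C[C@@]2(C)OC(=CC2=O)/C(C)=C\[C@H]2OC(=O)[C@@H](C)[C@@H]21
F8 | step 6 | 2-[(4R)-2,2,4-trimethyl-5-oxo-1,3-dioxolan-4-yl]acetic acid | CC1(C)OC(=O)[C@@](C)(CC(=O)O)O1
F9 | step 6 | (5R)-5-(2-hydroxyethyl)-2,2,5-trimethyl-1,3-dioxolan-4-one | CC1(C)OC(=O)[C@@](C)(CCO)O1
F10 | step 6 | (5R)-5-{2-[(4-methoxybenzyl)oxy]ethyl}-2,2,5-trimethyl-1,3-dioxolan-4-one | COc1ccc(COCC[C@@]2(C)OC(C)(C)OC2=O)cc1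
F11 | step 6 | (3R,7Z)-9-[(tert-butyldiphenylsilyl)oxy]-3-hydroxy-1-[(4-methoxybenzyl)oxy]-3,7-dimethylnon-7-en-5-yn-4-one | COc1ccc(COCC[C@@](C)(O)C(=O)C#C/C(C)=C\CO[Si](c2ccccc2)(c2ccccc2)C(C)(C)C)cc1
F12 | step 2 | methyl (5Z)-7-[(tert-butyldiphenylsilyl)oxy]-2-hydroxy-2,5-dimethylhept-5-en-3-ynoate (racemic) | COC(=O)C(C)(O)C#C/C(C)=C\CO[Si](c1ccccc1)(c1ccccc1)C(C)(C)C
F13 | step 2 | (5Z)-7-[(tert-butyldiphenylsilyl)oxy]-2-hydroxy-2,5-dimethylhept-5-en-3-ynoic acid (racemic) | OC(=O)C(C)(O)C#C/C(C)=C\CO[Si](c1ccccc1)(c1ccccc1)C(C)(C)C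
F14 | step 2 | (2R,5Z)-7-[(tert-butyldiphenylsilyl)oxy]-2-hydroxy-2,5-dimethylhept-5-en-3-ynoic acid | OC(=O)[C@](C)(O)C#C/C(C)=C\CO[Si](c1ccccc1)(c1ccccc1)C(C)(C)C
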